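## Analysis of the target

Carbons are numbered C1 to C22 in the order in which they are written in the target SMILES (oxygens not counted). C1–C3 are the isopropenyl group, C14 is the methyl group on C13, C7 and C10 are the carbonyl carbons, and C18 and C21 carry the phenolic oxygens.

The skeleton is pentacyclic:
- ring A: the hydroquinone C17–C22;
- ring B: C6–C7–C8–C9–C10–C11, a cyclohexane-1,4-dione;
- ring C: the cyclohexene C6, C11, C12, C13, C15, C16;
- ring D: the five-membered ring C6, C11, C22, C17, C16;
- ring E: the cyclopentane C4, C5, C6, C7, C8.

Rings C and D form a benzobicyclo[3.2.1]octadiene with C6 as the one-carbon bridge. Rings B and E form a bicyclo[3.2.1]octan-8-one with C7 as the bridge.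

There are five stereocentres (C4, C6, C8, C11, C16). C6 belongs to four rings and sits next to the second quaternary carbon, C11. Because every ring fusion is a bridge, most of the relative configuration is dictated. The arene spans C16 and C11 on the face of ring C that is syn to C7 and anti to C5. C8 can only bond to C4 on the side of C5. The one free choice is the isopropenyl group on C4, which points toward the C7 bridge (exo).

Sensitive groups are the air-sensitive hydroquinone, the 1,1-disubstituted alkene that lies within bonding distance of the strained C7 carbonyl (acid and Lewis acid), the C13=C15 alkene, whose position is not held by conjugation, and the 1,4-diketone.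

The hard points are the arylated quaternary C11 beside quaternary C6, the C10 carbonyl (which has no activating neighbour once C11 is quaternary), the regiochemistry of the ring C alkene, and the need to tell three ketone-level carbons (C7, C10, C13) apart.

The strategy rests on one feature. C6 is the angular carbon of the decalin made of rings B and C, it bears the C7 ketone and the prenyl-derived C5, and C13 is a latent enone carbonyl. This is the pattern of a Wieland–Miescher ketone with prenyl in place of methyl.

## Retrosynthetic reasoning

**23 from 21 (through 22).** The two O–CH3 bonds are cut last. A free hydroquinone would not survive the oxidants, bases and Lewis acids of the route, and methyl ethers are inert to all of them. Removal must avoid strong acid because of the isopropenyl group, so the forward reaction is an oxidative demethylation to quinone 22 followed by reduction.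

**21 from 19 (through 20).** The C10 carbonyl is traced back to a silyl-protected secondary alcohol. C10 is kept below the ketone level until the end for two reasons. A C10 ketone beside the C11=C12 double bond would make an enedione and offer C12 to the arene as a second site. A C10 ketone would also compete with C13 for base later on (enolisation toward C9).

**19 from 16 (through 17 and 18).** The C13–C14 bond is cut; methyl is introduced by cross-coupling of enol triflate 18. The position of the double bond (C13=C15, not C12=C13) must come from the direction of enolisation of ketone 16. That is manageable only if C13 is the sole enolisable carbonyl, so C7 must already be locked in its bicycle and C10 masked.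

**16 from 14 (through 15).** The C11–C22 bond is cut. It closes ring D and makes C11 quaternary. C22 can reach C11 only from the face on which the arene already stands, so C11 is set without a choice. The forward reaction is an intramolecular Friedel–Crafts conjugate addition to the C11=C12–C13=O enone. C22 is the only ring A carbon within reach, so no directing group is needed.

**14 from 12 and 13.** The C16–C17 bond is cut. In dienone 12 the two β-carbons differ sharply (C11 fully substituted, C16 a methine), so conjugate arylation with boronic acid 13 is regioselective. The forward step must place the aryl group on the face syn to C7; a chiral catalyst is used for that.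

**12 from 9 (through 10 and 11).** The C10–O bond is cut. C10 is the vinylogous position of the C13 carbonyl through C11=C12, so oxygen can be brought in through trienol ether 10. This has to happen before C11 becomes quaternary, because afterwards C10 is an unactivated methylene.

**9 from 8.** The C4–C8 bond is cut, which opens ring E to a prenyl group on C6. The closure is placed here and not at the end because in 8 the C7 ketone carries the only α-hydrogens of the molecule and no electron-rich arene is present. Once closed, C7 can no longer enolise, which every later base step needs. The forward reaction must form the bond and leave C2 as an isopropenyl group, hence an oxidative radical cyclisation.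

**8 from 7.** The C15=C16 double bond is removed. Forward, this is a dehydrogenation of the enone that leaves the saturated C7 ketone alone.

**7 from 5 (through 6).** The C11=C12 bond is cut back to the ring carbonyl C11 and the methyl ketone carbon C12. Triketone 5 is achiral and its two ring carbonyls are enantiotopic. The aldol condensation that chooses between them creates C6, the stereocentre from which all others follow. This is the step the route is built around.

**5 from 3 and 4; 3 from 1 and 2.** The C6–C16 bond is cut by a Michael disconnection and the C6–C5 bond by an enolate alkylation, which leads to three commodity chemicals.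

## Alternatives that were turned down

**Alternative 1:** The C4–C8 bond (ring E) is disconnected last. The substrate is the prenyl ketone A2, which already contains rings A–D, a C10 dioxolane and the ring A dimethyl ether; the product is A1.
- Forward key step: Mn(OAc)3 (trivalent manganese) oxidises the enol of the C7 ketone to the C8 radical. This adds 5-exo to C4, and Cu(OAc)2 (divalent copper) turns the tertiary C2 radical into the isopropenyl alkene.
- For it: one step, no prefunctionalisation. The isopropenyl group and its strained ketone neighbour appear only after every Lewis acid and base step; on this point it is stronger than the chosen route, which carries them through the Friedel–Crafts step. The aryl group would also be added while the prenyl chain still rotates freely and shields one face, a clearer substrate bias than in 12.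
- Against it: in A2 the oxidant in hot acetic acid meets an oxidisable dimethoxyarene, the doubly activated C16–H, the ring C alkene and an acid-labile dioxolane, all in the last skeletal step. C7 must stay enolisable through the middle of the route, where a C13 ketone has to be turned regioselectively into the C13=C15 enol triflate in its presence. The disconnection also says nothing about how C6 is set.
- Comparison: the chosen route uses the same bond construction (step 5) but on 8, where C8 carries the only α-hydrogens and no arene exists. It pays for this with a catalyst-controlled arylation and a longer life for the isopropenyl group.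

**Alternative 2:** Ring A is disconnected at C17–C22, C18–C19 and C20–C21. The substrate is the 1,6-diyne A4, which has alkynylboronate arms on C16 and C11, plus acetylene A5; the product is A3.
- Forward key step: CpCo(CO)2 or Cp*RuCl(cod) couples the two alkynes to a metallacyclopentadiene, A5 inserts, and reductive elimination closes ring A and ring D together.
- For it: no Friedel–Crafts reaction at a quaternary carbon, and the two C–B bonds give the phenols by mild oxidation, so no demethylation is needed. On both points it is stronger than the chosen route. 1,6-Diynes are the best substrates for this cyclotrimerisation.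
- Against it: A4 must already contain quaternary C11 with an alkynyl group anti to the prenyl group, beside quaternary C6. The hardest centre is therefore moved into the substrate, not solved. The enedione of ring B in A4 is itself a good two-electron partner and can take the place of A5. The metallacycle has to span the one-carbon bridge C6. Oxidising two boronates with basic peroxide next to an enedione is unsafe. C6 is again not addressed.
- Comparison: the chosen route attaches a ready-made arene in two steps (9 and 10), with the configuration of C16 and C11 relayed from C6.

**Alternative 3:** The C6–C16 bond is disconnected. The substrate is the biaryl phenol A7, which has a prenyl group on C6 and a benzylic bromide at C16; the product is the dienone A6.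
- Forward key step: base gives the phenoxide, whose prenylated ortho carbon C6 displaces bromide at C16 (5-exo-tet). The phenol ring is dearomatised to a cyclohexa-2,4-dienone and the configuration of the biaryl axis is passed to C6.
- For it: rings A, B and D come from flat aromatic pieces by cross-coupling. The C11–C22 bond is simply the biaryl bond, and the C10 oxygen is present from the start as an enol ether. On these points it is stronger than the chosen route, which spends one difficult step on C11–C22 and five on the C10 oxygen.
- Against it: A7 is a tetra-ortho-substituted biaryl that must be made as one atropisomer. A6 is a 6,6-disubstituted cyclohexa-2,4-dienone of the kind that dimerises by cycloaddition. A6 also lacks ring C entirely: C12, C13, C14 and C15 would have to be bridged from the sp2 carbon C11 (making it quaternary) to the benzylic C16, with control at C16, and ring E is still missing. The key step therefore solves the easier half.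
- Comparison: the chosen route obtains C6 by catalysis from an achiral triketone and has ring C in place from the annulation, with its enone as the handle for C16, C11 and C13.

Key step: step 3

Remark: the C10 carbinol centre of 11–20 is drawn as the epimer expected from attack on the exo face (oxygen syn to the C7 bridge). Its configuration does not matter, because step 14 removes it.

## Route

Step 1
Reactants: 1 cyclohexane-1,3-dione; 2 1-bromo-3-methylbut-2-ene (prenyl bromide)
Product: 3 2-(3-methylbut-2-en-1-yl)cyclohexane-1,3-dione
Conditions: KOH (1.0 equiv), H2O, 0 °C → rt
Reagents that add atoms: none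
Why: Enolate C-alkylation: in water the potassium enolate of the 1,3-dione is hydrogen-bonded at oxygen and the soft allylic bromide reacts at the carbon between the carbonyls (the future C6); a slight deficit of bromide limits double alkylation.

Step 2
Reactants: 3 2-(3-methylbut-2-en-1-yl)cyclohexane-1,3-dione; 4 but-3-en-2-one (methyl vinyl ketone)
Product: 5 2-(3-methylbut-2-en-1-yl)-2-(3-oxobutyl)cyclohexane-1,3-dione
Conditions: Et3N (5 mol %), EtOAc, rt
Reagents that add atoms: none
Why: Michael addition of the acidic 2-substituted 1,3-dione to the enone under amine catalysis; C6 becomes quaternary but not yet stereogenic, since 5 keeps a mirror plane.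

Step 3
Reactants: 5 2-(3-methylbut-2-en-1-yl)-2-(3-oxobutyl)cyclohexane-1,3-dione
Product: 7 (8aR)-8a-(3-methylbut-2-en-1-yl)-3,4,8,8a-tetrahydronaphthalene-1,6(2H,7H)-dione, via cis-fused ketol 6 (not isolated)
Conditions: L-proline (30 mol %), DMSO, 25 °C; then 50 °C
Reagents that add atoms: none
Why: Hajos–Parrish–Eder–Sauer–Wiechert reaction, used here to desymmetrise a 2,2-disubstituted cyclohexane-1,3-dione. L-Proline condenses with the unhindered methyl ketone (C13) to an enamine whose carbon C12 is the nucleophile. The carboxylic acid of the catalyst hydrogen-bonds to one of the two enantiotopic ring carbonyls and C12 adds to it through a chair-like transition state with the anti enamine, a 6-(enolendo)-exo-trig closure that forms C11–C12 and ring C in the cis-fused ketol 6. Loss of water through the iminium/enamine gives the C11=C12 enone, erases the carbinol centre and leaves C6 as the only stereocentre. C6 is not touched by the reaction; it becomes stereogenic only because the two carbonyls are told apart, so the controlling element is the (S) configuration of the catalyst, which in the methyl series leads to the (S)-Wieland–Miescher ketone, and the same spatial sense with C5 in place of methyl is the (8aR) enone 7 needed for C6 of the target. The selectivity required is enantiotopic-group selectivity between C7 and C11; 5 has a mirror plane through C6 and C9, so the substrate offers no bias and the catalyst alone decides. Chemoselectivity (enamine of the methyl ketone, not of a ring ketone) follows from sterics, and the prenyl alkene is inert under these conditions.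

Step 4
Reactants: 7 (8aR)-8a-(3-methylbut-2-en-1-yl)-3,4,8,8a-tetrahydronaphthalene-1,6(2H,7H)-dione
Product: 8 (8aS)-8a-(3-methylbut-2-en-1-yl)-3,4-dihydronaphthalene-1,6(2H,8aH)-dione (cross-conjugated dienone; same spatial arrangement at C6 as in 7)
Conditions: DDQ (1.3 equiv), 1,4-dioxane, reflux
Reagents that add atoms: none
Why: Quinone dehydrogenation of an enone to the cross-conjugated dienone, as in the 1,2-dehydrogenation of steroidal 4-en-3-ones: DDQ takes hydride from C16 of the cross-conjugated dienol; the saturated C7 ketone and the isolated prenyl alkene are not activated toward hydride loss. The new C15=C16 bond removes every α-hydrogen next to C13, which step 5 relies on.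

Step 5
Reactants: 8 (8aS)-8a-(3-methylbut-2-en-1-yl)-3,4-dihydronaphthalene-1,6(2H,8aH)-dione
Product: 9 10-(prop-1-en-2-yl)tricyclo[7.2.1.0^1,6]dodeca-2,5-diene-4,12-dione (C4–C8 bond formed; isopropenyl on C4 exo i.e. syn to the C7 bridge)
Conditions: Mn(OAc)3·2H2O (2.2 equiv), Cu(OAc)2·H2O (0.5 equiv), AcOH, 80 °C
Reagents that add atoms: none
Why: Oxidative free-radical cyclisation of an unsaturated ketone: the manganese enolate of the C7 ketone (C8 carries the only α-hydrogens of 8) gives the C8 radical, which adds 5-exo-trig to C4 of the prenyl group, and divalent copper oxidises the tertiary C2 radical to the isopropenyl alkene. C8 can bond only on the ring B face that carries C5, and in the transition state the CMe2 terminus turns away from the C9–C10–C11 bridge, which places the isopropenyl group exo on C4. The bridged ketone formed cannot enolise, so it is not oxidised further.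

Step 6
Reactants: 9 tricyclic dienone
Product: 10 tert-butyldimethylsilyl trienol ether of 9 (silyloxy group on C13; double bonds C10=C11 and C12=C13 and C15=C16)
Conditions: TBSOTf (1.3 equiv), Et3N (2.0 equiv), CH2Cl2, −78 → 0 °C
Reagents that add atoms: tert-butyldimethylsilyl trifluoromethanesulfonate, CC(C)(C)[Si](C)(C)OS(=O)(=O)C(F)(F)F
Why: Soft enolisation: O-silylation of the dienone and loss of a C10 hydrogen, the only acidic position left (C7 is flanked by quaternary C6 and bridgehead C8), give the linear trienol ether.

Step 7
Reactants: 10 trienol silyl ether
Product: 11 C10-hydroxy dienone (9 with OH on C10; OH exo i.e. on the face turned toward the C7 bridge)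
Conditions: mCPBA (1.05 equiv), CH2Cl2, −20 °C; aq. NaHCO3 work-up
Reagents that add atoms: 3-chloroperbenzoic acid, O=C(OO)c1cccc(Cl)c1
Why: Vinylogous Rubottom oxidation: the peracid attacks the electron-rich terminal C10=C11 bond of the trienol ether, as in the 6-hydroxylation of steroidal 3,5-dienol ethers, and collapse with loss of the silyl group restores the dienone with oxygen on C10; the 1,1-disubstituted isopropenyl alkene reacts far more slowly. Attack from the exo face is expected because the endo face is screened by the C5 methylene.

Step 8
Reactants: 11 C10-hydroxy dienone
Product: 12 C10 tert-butyldimethylsilyl ether of 11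
Conditions: TBSOTf (1.5 equiv), 2,6-lutidine (3 equiv), CH2Cl2, −40 → 0 °C
Reagents that add atoms: tert-butyldimethylsilyl trifluoromethanesulfonate, CC(C)(C)[Si](C)(C)OS(=O)(=O)C(F)(F)F
Why: Silylation of a hindered secondary alcohol with the silyl triflate; the ether keeps C10 at the alcohol level through the organometallic, Lewis acid and strong-base steps that follow.

Step 9
Reactants: 12 C10-silyloxy dienone; 13 (2,5-dimethoxyphenyl)boronic acid
Product: 14 C16-aryl enone (2,5-dimethoxyphenyl on C16 syn to C7 and anti to C5; C11=C12–C13=O enone; C15 methylene)
Conditions: [Rh(OH)((R)-BINAP)]2 (3 mol %), 13 (2.5 equiv), 1,4-dioxane/H2O 10:1, 40 °C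
Reagents that add atoms: none
Why: Hayashi–Miyaura reaction (rhodium-catalysed conjugate addition of an arylboronic acid): only C16 is an accessible β-carbon, C11 being fully substituted. The aryl–rhodium species adds to the enone face chosen by the ligand; since (S)-BINAP gives (S)-3-arylcyclohexanones, the (R)-ligand should deliver the aryl group to the C16 face that is syn to C7, which sets C16. The hydroxo complex of monovalent rhodium needs no added base, which spares the 4-acyl dienone from nucleophilic cleavage, and water protonates the rhodium enolate at C15.

Step 10
Reactants: 14 C16-aryl enone
Product: 16 pentacyclic ketone (C11–C22 bond formed; C13 ketone with C12 and C15 methylenes; C10 silyl ether; ring A dimethyl ether), via chloro(methyl)aluminium enolate 15 (not isolated)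
Conditions: Me2AlCl (3 equiv), CH2Cl2, −78 → −20 °C; aq. KNaC4H4O6 work-up
Reagents that add atoms: none
Why: Intramolecular Friedel–Crafts conjugate addition (5-exo-trig): C22, ortho to C17 and activated by the C21 methoxy group, is the only arene carbon that can reach the Lewis acid-activated β-carbon C11, and it can do so only from the face on which the arene already stands, which fixes C11. Me2AlCl takes up the proton released on rearomatisation as methane, so no Brønsted acid meets the isopropenyl group or the silyl ether; addition of the arene to the C7 carbonyl would be reversible, because the resulting carbinol cannot dehydrate across a bridgehead. Work-up protonates the enolate at C12.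

Step 11
Reactants: 16 pentacyclic ketone
Product: 18 C13 enol triflate (C13=C15 double bond), via potassium enolate 17 (not isolated)
Conditions: KN(SiMe3)2 (1.1 equiv), THF, −78 °C; then PhNTf2 (1.2 equiv), −78 → −20 °C
Reagents that add atoms: N-phenylbis(trifluoromethanesulfonimide), O=S(=O)(N(c1ccccc1)S(=O)(=O)C(F)(F)F)C(F)(F)F
Why: Kinetic enolisation and O-triflation: C13 is now the only enolisable carbonyl (C7 is bridgehead-locked, C10 is an ether), and the bulky amide base should remove a C15 hydrogen, next to the C16 methine, in preference to the neopentyl C12 hydrogens beside quaternary C11 and its silyloxy-bearing neighbour.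

Step 12
Reactants: 18 C13 enol triflate
Product: 19 C13-methyl alkene (C13(CH3)=C15; C10 silyl ether; ring A dimethyl ether)
Conditions: Pd(PPh3)4 (5 mol %), MeZnCl (2 equiv), THF, 0 °C → rt
Reagents that add atoms: methylzinc chloride, C[Zn]Cl
Why: Negishi coupling of an alkenyl triflate; oxidative addition, transmetalation and reductive elimination keep the double bond where the triflate fixed it, and the organozinc reagent does not add to the shielded C7 ketone.

Step 13
Reactants: 19 C13-methyl alkene
Product: 20 C10 alcohol
Conditions: HF·pyridine, pyridine, THF, 0 °C → rt
Reagents that add atoms: none
Why: Fluoride-mediated cleavage of the silyl ether under buffered conditions that do not protonate the isopropenyl or ring C alkene.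

Step 14
Reactants: 20 C10 alcohol
Product: 21 dimethyl ether of the target (C7 and C10 ketones)
Conditions: Dess–Martin periodinane (1.5 equiv), CH2Cl2, rt
Reagents that add atoms: none
Why: Dess–Martin oxidation of a hindered secondary alcohol under neutral conditions; C11 is quaternary and C8 a bridgehead, so the new 1,4-diketone has no epimerisable centre.

Step 15
Reactants: 21 dimethyl ether of the target
Product: 23 target CNP0287617.1, via quinone 22 (not isolated)
Conditions: (NH4)2Ce(NO3)6 (2.5 equiv), MeCN/H2O 2:1, 0 °C; then aq. Na2S2O4, EtOAc, rt
Reagents that add atoms: water, O
Why: Oxidative demethylation of the 1,4-dimethoxyarene by tetravalent cerium to the para-quinone (the quinone oxygens come from water, methanol is lost), then dithionite reduction to the hydroquinone. No acid strong enough to protonate the alkenes is involved, and the quinone cannot tautomerise toward C16 because that carbon is a bridgehead.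

## Compound list

1 | cyclohexane-1,3-dione | O=C1CCCC(=O)C1 | starting material
2 | 1-bromo-3-methylbut-2-ene (prenyl bromide) | CC(C)=CCBr | starting material
3 | 2-(3-methylbut-2-en-1-yl)cyclohexane-1,3-dione | CC(C)=CCC1C(=O)CCCC1=O | intermediate
4 | but-3-en-2-one (methyl vinyl ketone) | C=CC(C)=O | starting material
5 | 2-(3-methylbut-2-en-1-yl)-2-(3-oxobutyl)cyclohexane-1,3-dione | CC(C)=CCC1(CCC(C)=O)C(=O)CCCC1=O | intermediate
6 | (4aS,8aR)-4a-hydroxy-8a-(3-methylbut-2-en-1-yl)octahydronaphthalene-1,6-dione (cis-fused ketol, OH cis to prenyl) | CC(C)=CC[C@@]12C(=O)CCC[C@]1(O)CC(=O)CC2 | intermediate (not isolated)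
7 | (8aR)-8a-(3-methylbut-2-en-1-yl)-3,4,8,8a-tetrahydronaphthalene-1,6(2H,7H)-dione | CC(C)=CC[C@@]12C(=O)CCCC1=CC(=O)CC2 | intermediate
8 | (8aS)-8a-(3-methylbut-2-en-1-yl)-3,4-dihydronaphthalene-1,6(2H,8aH)-dione | CC(C)=CC[C@@]12C(=O)CCCC1=CC(=O)C=C2 | intermediate
9 | 10-(prop-1-en-2-yl)tricyclo[7.2.1.0^1,6]dodeca-2,5-diene-4,12-dione (ring E closed, isopropenyl exo on C4) | C=C(C)[C@H]1C[C@@]23C(=O)[C@@H]1CCC2=CC(=O)C=C3 | intermediate
10 | C13 tert-butyldimethylsilyl trienol ether of 9 | C=C(C)[C@H]1C[C@@]23C(=O)[C@@H]1CC=C2C=C(O[Si](C)(C)C(C)(C)C)C=C3 | intermediate
11 | C10-hydroxy derivative of 9 (OH exo) | C=C(C)[C@H]1C[C@@]23C(=O)[C@@H]1C[C@H](O)C2=CC(=O)C=C3 | intermediate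
12 | C10 tert-butyldimethylsilyl ether of 11 | C=C(C)[C@H]1C[C@@]23C(=O)[C@@H]1C[C@H](O[Si](C)(C)C(C)(C)C)C2=CC(=O)C=C3 | intermediate
13 | (2,5-dimethoxyphenyl)boronic acid | COc1ccc(OC)c(B(O)O)c1 | starting material
14 | C16-(2,5-dimethoxyphenyl) enone (aryl syn to C7, anti to C5) | C=C(C)[C@H]1C[C@@]23C(=O)[C@@H]1C[C@H](O[Si](C)(C)C(C)(C)C)C2=CC(=O)C[C@@H]3c1cc(OC)ccc1OC | intermediate
15 | chloro(methyl)aluminium enolate of 16 (C12=C13–O–Al) | C=C(C)[C@H]1C[C@@]23C(=O)[C@@H]1C[C@H](O[Si](C)(C)C(C)(C)C)[C@@]21C=C(O[Al](C)Cl)C[C@@H]3c2c(OC)ccc(OC)c21 | intermediate (not isolated)
16 | pentacyclic C13 ketone (ring D closed, C10 silyl ether, ring A dimethyl ether) | C=C(C)[C@H]1C[C@@]23C(=O)[C@@H]1C[C@H](O[Si](C)(C)C(C)(C)C)[C@@]21CC(=O)C[C@@H]3c2c(OC)ccc(OC)c21 | intermediate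
17 | potassium C13=C15 enolate of 16 | C=C(C)[C@H]1C[C@@]23C(=O)[C@@H]1C[C@H](O[Si](C)(C)C(C)(C)C)[C@@]21CC([O-])=C[C@@H]3c2c(OC)ccc(OC)c21.[K+] | intermediate (not isolated)
18 | C13 enol triflate (C13=C15) | C=C(C)[C@H]1C[C@@]23C(=O)[C@@H]1C[C@H](O[Si](C)(C)C(C)(C)C)[C@@]21CC(OS(=O)(=O)C(F)(F)F)=C[C@@H]3c2c(OC)ccc(OC)c21 | intermediate
19 | C13-methyl alkene, C10 silyl ether | C=C(C)[C@H]1C[C@@]23C(=O)[C@@H]1C[C@H](O[Si](C)(C)C(C)(C)C)[C@@]21CC(C)=C[C@@H]3c2c(OC)ccc(OC)c21 | intermediate
20 | C10 alcohol | C=C(C)[C@H]1C[C@@]23C(=O)[C@@H]1C[C@H](O)[C@@]21CC(C)=C[C@@H]3c2c(OC)ccc(OC)c21 | intermediate
21 | dimethyl ether of the target | C=C(C)[C@H]1C[C@@]23C(=O)[C@@H]1CC(=O)[C@@]21CC(C)=C[C@@H]3c2c(OC)ccc(OC)c21 | intermediate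
22 | para-quinone of the target | C=C(C)[C@H]1C[C@@]23C(=O)[C@@H]1CC(=O)[C@@]21CC(C)=C[C@@H]3C2=C1C(=O)C=CC2=O | intermediate (not isolated)
23 | CNP0287617.1 | C=C(C)[C@H]1C[C@@]23C(=O)[C@@H]1CC(=O)[C@@]21CC(C)=C[C@@H]3c2c(O)ccc(O)c21 | target

## Step count and least certain steps

Total step count: 15. Longest linear sequence: 15 steps (1 to 23); 2, 4 and 13 are bought.

**Step 3 (key step).** The most likely failure is erosion of the enantiotopic-group selection. The prenyl group is larger than the methyl group of the parent case, the cyclisation is slower, and an uncatalysed or poorly organised pathway can then compete; incomplete dehydration of 6 is a lesser concern. Step 9 helps, because its chiral catalyst should turn any mirror-image material into a separable diastereomer.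
Fallback, from 5 back to 7: the aldol condensation is run without chiral information (pyrrolidine, AcOH, toluene, 60 °C). This gives 7 mixed with its mirror image, the (8aS)-enantiomer of 7 F1, and the two are separated by preparative chromatography on a chiral stationary phase. Enantiopurity then comes from a resolution and no longer from the catalyst.

**Step 10.** Two processes threaten it. The arene may fail to attack, because C11 becomes quaternary next to quaternary C6 and the silyloxy group on C10, and a dimethoxybenzene is only a moderate nucleophile. Alternatively the Lewis acid may activate the C7 carbonyl, which the nearby isopropenyl group can capture in an ene or Prins-type closure.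
Fallback, from 12 back to 16: the arene is made a far better nucleophile and the ring is closed under base without any Lewis acid. (5-Hydroxy-2-methoxyphenyl)boronic acid F2 (from 3-bromo-4-methoxyphenol by palladium-catalysed borylation and hydrolysis) is added to 12 under the conditions of step 9 to give the phenol analogue of 14 F3. Cs2CO3 in DMF converts it into the phenoxide, whose ortho carbon C22 adds to C11 (attack through oxygen would need a seven-membered ring), giving the cyclised phenol F4. MeI and K2CO3 in acetone then turn F4 into 16.

**Step 9.** Three processes may interfere. The ligand and the substrate may be mismatched, so that the addition is slow or the aryl group leaks to the C5 face; the two faces of C16 in 12 differ little, since one is flanked by the C7 carbonyl oxygen and the other by a C5 hydrogen. The electron-rich boronic acid may protodeboronate. In wet solvent a nucleophile may cleave the C6–C7 bond with aromatisation of the dienone ring.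
Fallback, from 12 back to 14: copper-catalysed addition of commercial 2,5-dimethoxyphenylmagnesium bromide (CuBr·SMe2 cat., THF, −60 °C, NH4Cl work-up). This replaces boron-to-rhodium transmetalation in wet solvent by an organocopper reagent in an aprotic medium at low temperature. Control passes from the ligand to the substrate, where the magnesium and copper counter-ions can bridge to the C7 carbonyl oxygen, which lies on the required face. No new isolated compound is involved.

**Step 5.** Simple ketones enolise slowly toward trivalent manganese. During the long heating in acetic acid the prenyl group of 8 can leave C6 by a sigmatropic shift with aromatisation of the dienone ring, the vinylogous C10 position can be oxidised, or the tertiary radical can be over-oxidised to a cation that gives alkene isomers and acetate.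
Fallback, from 8 back to 9, by a two-electron closure at low temperature: SeO2 (cat.) with t-BuOOH oxidises the (E)-methyl group of the prenyl chain to the (E)-allylic alcohol F5, and ClCO2Me with pyridine gives the allylic methyl carbonate F6. The lithium enolate of the C7 ketone (LiN(SiMe3)2, THF, −78 °C; C8 again has the only α-hydrogens) is then cyclised with Pd(PPh3)4 in a Tsuji–Trost reaction. The π-allyl complex is attacked at its inner terminus C4 (attack at C1 would need a seven-membered ring holding an E alkene), which forms C4–C8 and leaves C1=C2 as the isopropenyl double bond.

**Step 11.** Deprotonation may take place at C12 as well as at C15. This would give the regioisomeric triflate and, after step 12, the C12=C13 alkene; the two α-methylenes differ only in the substitution of their neighbours.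
Fallback, from 16 back to 19: MeMgBr with CeCl3 (THF, −78 °C) adds to C13, the only accessible carbonyl (C7 is screened by the isopropenyl group on one face and by ring A on the other), giving the C13 tertiary alcohol F7 (methyl drawn syn to ring A; either epimer serves). SOCl2 and pyridine at −20 °C dehydrate it. The position of the double bond then depends on which β-hydrogen the base reaches in an anti elimination and no longer on an enolate, and any C12=C13 or exocyclic isomer is removed on AgNO3-impregnated silica.

## Further compounds

F1 | step 3 | (8aS)-8a-(3-methylbut-2-en-1-yl)-3,4,8,8a-tetrahydronaphthalene-1,6(2H,7H)-dione (enantiomer of 7) | CC(C)=CC[C@]12C(=O)CCCC1=CC(=O)CC2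
F2 | step 10 | (5-hydroxy-2-methoxyphenyl)boronic acid | COc1ccc(O)cc1B(O)O
F3 | step 10 | phenol analogue of 14 (5-hydroxy-2-methoxyphenyl on C16) | C=C(C)[C@H]1C[C@@]23C(=O)[C@@H]1C[C@H](O[Si](C)(C)C(C)(C)C)C2=CC(=O)C[C@@H]3c1cc(O)ccc1OC
F4 | step 10 | cyclised phenol (16 with OH in place of OCH3 on C21) | C=C(C)[C@H]1C[C@@]23C(=O)[C@@H]1C[C@H](O[Si](C)(C)C(C)(C)C)[C@@]21CC(=O)C[C@@H]3c2c(OC)ccc(O)c21
F5 | step 5 | (E)-allylic alcohol from 8 (C1 hydroxylated) | OC/C(C)=C/C[C@@]12C(=O)CCCC1=CC(=O)C=C2
F6 | step 5 | allylic methyl carbonate of F5 | COC(=O)OC/C(C)=C/C[C@@]12C(=O)CCCC1=CC(=O)C=C2
F7 | step 11 | C13 tertiary alcohol from 16 (C13 bears OH and CH3) | C=C(C)[C@H]1C[C@@]23C(=O)[C@@H]1C[C@H](O[Si](C)(C)C(C)(C)C)[C@@]21C[C@@](C)(O)C[C@@H]3c2c(OC)ccc(OC)c21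
F0 | step 9 | none | none
A1 | alternative 1 | target skeleton with C10 dioxolane and ring A dimethyl ether (product of the radical closure) | C=C(C)[C@H]1C[C@@]23C(=O)[C@@H]1CC4(OCCO4)[C@@]21CC(C)=C[C@@H]3c2c(OC)ccc(OC)c21
A2 | alternative 1 | prenyl ketone with rings A to D, C10 dioxolane and ring A dimethyl ether (substrate of the radical closure) | CC(C)=CC[C@@]23C(=O)CCC4(OCCO4)[C@@]21CC(C)=C[C@@H]3c2c(OC)ccc(OC)c21
A3 | alternative 2 | bis-borylated benzobicyclo[3.2.1]octadiene enedione (product of the cyclotrimerisation) | CC(C)=CC[C@@]23C(=O)C=CC(=O)[C@@]21CC(C)=C[C@@H]3c2c(B4OC(C)(C)C(C)(C)O4)ccc(B4OC(C)(C)C(C)(C)O4)c21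
A4 | alternative 2 | 1,6-diyne with alkynylboronate arms on C16 and C11 (substrate of the cyclotrimerisation) | CC(C)=CC[C@@]23C(=O)C=CC(=O)[C@@]2(C#CB4OC(C)(C)C(C)(C)O4)CC(C)=C[C@@H]3C#CB4OC(C)(C)C(C)(C)O4
A5 | alternative 2 | acetylene | C#C
A6 | alternative 3 | prenyl fluorenone-type dienone with C10 enol ether (product of the dearomatising cyclisation) | CC(C)=CC[C@@]12C(=O)C=CC(OC)=C1c1c(OC)ccc(OC)c1C2
A7 | alternative 3 | biaryl phenol with benzylic bromide at C16 (single atropisomer; the axis is not expressed in this SMILES) | CC(C)=CCc1c(O)ccc(OC)c1-c1c(OC)ccc(OC)c1CBr
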